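**Retrosynthetic overview**

1. The acetate comes from tertiary alcohol 30. The bond between the CH2 arm on C4 of the lactone core and the carbinol carbon of ring A is cut to iodide 22 and (R)-4-bromo-3,3-dimethylcyclohexanone 28 (samarium Barbier reaction). Ring A is made separately by bromonium cyclisation and resolved. The core is numbered as 11-oxatricyclo[4.3.2.0^1,5]undecan-10-one.
2. The γ-lactone (C1–C10–O11–C6–C5, last ring formed) is opened to cyclohexene ester 21; the CH2I arm goes back to the exocyclic methylene of 18.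
3. The cyclopentane (C1–C5) and the cyclohexene (C1, C5–C9) of 18 are formed together by an intramolecular Diels–Alder reaction of tetraene 17 (new bonds C1–C5 and C8–C9).
4. Tetraene 17 is built from prop-2-yn-1-ol used twice (two copper-catalysed anti-carbomagnesiations fix both Z alkenes) and 2,4-dibromobut-1-ene (Negishi coupling).
5. Feature on which the strategy rests: C9 (CHBr) and C1 (quaternary, carboxyl-bearing) are adjacent and cis, and C1 lies on the C1–C5 bond shared by the cyclopentane and the cyclohexane. A Z-bromoacrylate tethered by three carbons to a Z-diene therefore delivers both rings and this cis pair in one step.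

Key step: step 9

Remark: 2,4-dibromobut-1-ene is taken as purchasable, and the (S)-configured catalyst is written for step 9 on the assumption that it leaves open the dienophile face leading to the (3aR,4R,7aR) adduct; if the opposite sense is found, the mirror-image catalyst is used.

**Route**

Step 1
Reactants: 1 prop-2-yn-1-ol
Product: 4 (2Z)-3-iodo-2-methylprop-2-en-1-ol, via bromomagnesium prop-2-yn-1-olate 2 (not isolated), via alkenylmagnesium alkoxide 3 (not isolated)
Conditions: MeMgBr (3 equiv), CuI (10 mol%), THF/Et2O, −10 °C to rt; then I2, −10 °C; aq. NH4Cl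
Reagents that add atoms: methylmagnesium bromide, C[Mg]Br; iodine, II
Why: Copper-catalysed anti-carbomagnesiation of the magnesium propargyl alkoxide puts methyl on C2 and magnesium on C3 cis to the CH2O group (chelate), and iodinolysis of the C–Mg bond with retention should give the Z iodide.

Step 2
Reactants: 4 (2Z)-3-iodo-2-methylprop-2-en-1-ol
Product: 5 (2Z)-3-iodo-2-methylprop-2-enal
Conditions: activated MnO2 (15 equiv), CH2Cl2, rt, dark; used at once
Reagents that add atoms: none
Why: Allylic oxidation with MnO2 is neutral and mild, so the Z geometry of the β-iodo enal should survive if the aldehyde is not stored.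

Step 3
Reactants: 5 (2Z)-3-iodo-2-methylprop-2-enal
Product: 6 (1Z)-1-iodo-2-methylbuta-1,3-diene
Conditions: Ph3PCH3Br, NaHMDS, THF, −78 to 0 °C; kept as a pentane/Et2O solution
Reagents that add atoms: methyltriphenylphosphonium bromide, C[P+](c1ccccc1)(c1ccccc1)c1ccccc1.[Br-]
Why: Wittig methylenation with the non-stabilised ylide at low temperature converts the aldehyde into the terminal vinyl group without touching the alkenyl iodide or its geometry.

Step 4
Reactants: 6 (1Z)-1-iodo-2-methylbuta-1,3-diene; 7 2,4-dibromobut-1-ene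
Product: 10 (3Z)-7-bromo-3-methyl-5-methylidenehepta-1,3-diene, via dienyllithium 8 (not isolated), via dienylzinc chloride 9 (not isolated)
Conditions: t-BuLi (2 equiv), Et2O, −78 °C; ZnCl2, THF, −78 to 0 °C; then 7, Pd(PPh3)4 (5 mol%), THF, 0 °C to rt
Reagents that add atoms: none
Why: Iodine–lithium exchange and transmetalation to zinc retain the alkene geometry, and the Negishi coupling is chemoselective because Pd(PPh3)4 inserts into the alkenyl C–Br bond of 7 and leaves the primary alkyl bromide untouched.

Step 5
Reactants: 10 (3Z)-7-bromo-3-methyl-5-methylidenehepta-1,3-diene; 1 prop-2-yn-1-ol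
Product: 14 (2Z,6Z)-2-(bromomethylidene)-7-methyl-5-methylidenenona-6,8-dien-1-ol, via triene Grignard reagent 11 (not isolated), via chloromagnesium prop-2-yn-1-olate 12 (not isolated), via alkenylmagnesium adduct 13 (not isolated)
Conditions: 10, Mg, THF, 25 °C; 1 + i-PrMgCl (1.0 equiv), THF, 0 °C; combine (11 : 12 = 1.5 : 1), CuI (15 mol%), −10 °C to rt; then BrCl2CCCl2Br, −40 to 0 °C; aq. NH4Cl
Reagents that add atoms: 1,2-dibromo-1,1,2,2-tetrachloroethane, BrC(Cl)(Cl)C(Cl)(Cl)Br
Why: One equivalent of i-PrMgCl removes only the hydroxyl proton of 1 (propane leaves), a second copper-catalysed anti-carbomagnesiation then adds the alkyl Grignard reagent 11 to C2 of the chloromagnesium propargyl alkoxide, and the alkenylmagnesium, held cis to CH2O by chelation, is brominated with retention by a positive-bromine donor that does not add to the triene (surplus 11 is returned as 10 by the same reagent).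

Step 6
Reactants: 14 (2Z,6Z)-2-(bromomethylidene)-7-methyl-5-methylidenenona-6,8-dien-1-ol
Product: 15 (2Z,6Z)-2-(bromomethylidene)-7-methyl-5-methylidenenona-6,8-dienal
Conditions: activated MnO2 (15 equiv), CH2Cl2, rt
Reagents that add atoms: none
Why: Chemoselective MnO2 oxidation of the allylic alcohol leaves the triene and the alkenyl bromide geometry unchanged.

Step 7
Reactants: 15 (2Z,6Z)-2-(bromomethylidene)-7-methyl-5-methylidenenona-6,8-dienal
Product: 16 (2Z,6Z)-2-(bromomethylidene)-7-methyl-5-methylidenenona-6,8-dienoic acid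
Conditions: NaClO2, NaH2PO4, 2-methylbut-2-ene (excess), t-BuOH/H2O, 0 °C
Reagents that add atoms: sodium chlorite, [Na+].[O-]Cl=O
Why: Pinnick oxidation takes the enal to the acid under buffered conditions, with the alkene scavenger intercepting hypochlorous acid before it can attack the triene.

Step 8
Reactants: 16 (2Z,6Z)-2-(bromomethylidene)-7-methyl-5-methylidenenona-6,8-dienoic acid
Product: 17 methyl (2Z,6Z)-2-(bromomethylidene)-7-methyl-5-methylidenenona-6,8-dienoate
Conditions: MeI, K2CO3, DMF, rt
Reagents that add atoms: iodomethane, CI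
Why: O-alkylation of the carboxylate (SN2 at methyl) is mild enough to leave the β-bromoacrylate geometry and the triene intact.

Step 9
Reactants: 17 methyl (2Z,6Z)-2-(bromomethylidene)-7-methyl-5-methylidenenona-6,8-dienoate
Product: 18 methyl (3aR,4R,7aR)-4-bromo-7-methyl-1-methylidene-1,2,3,4,5,7a-hexahydro-3aH-indene-3a-carboxylate (cis-fused; Br cis to CO2Me)
Conditions: (S)-3,3-diphenyl-1-(2-methylphenyl)tetrahydro-1H,3H-pyrrolo[1,2-c][1,3,2]oxazaborole + Tf2NH (20 mol% each), CH2Cl2 (0.01 M), −40 °C to rt
Reagents that add atoms: none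
Why: The triflimide-activated oxazaborolidinium ion binds the ester carbonyl and lowers the LUMO of the Z-bromoacrylate, so that a concerted, asynchronous, suprafacial [4+2] cycloaddition with the tethered Z-diene can run far below the temperature at which the cis-hexatriene unit of 17 would electrocyclise; the closest known reaction type is the chiral Lewis acid catalysed type 1 intramolecular Diels–Alder reaction of 1,3,8-nonatrienes with ester-activated dienophiles. The cyclohexene closes through the two new σ bonds of the cycloaddition (C7a–C3a and C5–C4), and the cyclopentane closes through the C7a–C3a bond alone as the fused tether ring, with the tether exo and the ester endo. C3a and C7a come out cis because a Z-diene joined to the dienophile by three atoms can reach only the cis-fused transition state, and C4 follows from the Z geometry of the bromoacrylate, which is carried over suprafacially so that Br and CO2Me stay cis. The absolute configuration depends on which dienophile face the bound catalyst leaves open, its aryl group covering the other. The step needs periselectivity for the inner diene, which the short tether secures because the diene that includes the methylidene could only give a bridged anti-Bredt ring, and enantiofacial selectivity, which the catalyst must supply.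

Step 10
Reactants: 18 methyl (3aR,4R,7aR)-4-bromo-7-methyl-1-methylidene-1,2,3,4,5,7a-hexahydro-3aH-indene-3a-carboxylate
Product: 20 methyl (1S,3aR,4R,7aR)-4-bromo-1-(hydroxymethyl)-7-methyl-1,2,3,4,5,7a-hexahydro-3aH-indene-3a-carboxylate, via B-alkyl-9-borabicyclo[3.3.1]nonane 19 (not isolated)
Conditions: 9-BBN (1.5 equiv), THF, 0 °C to rt; then NaBO3·4H2O, THF/H2O, rt
Reagents that add atoms: sodium perborate, [Na+].[Na+].O[B-]1(O)OO[B-](O)(O)OO1
Why: Anti-Markovnikov hydroboration with 9-BBN picks the 1,1-disubstituted exocyclic alkene over the trisubstituted ring alkene and should deliver hydrogen to C1 from the convex face (the side of the angular H and ester, away from C7 and its methyl group), which sets C1, and perborate oxidation retains configuration.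

Step 11
Reactants: 20 methyl (1S,3aR,4R,7aR)-4-bromo-1-(hydroxymethyl)-7-methyl-1,2,3,4,5,7a-hexahydro-3aH-indene-3a-carboxylate
Product: 21 methyl (1S,3aR,4R,7aR)-4-bromo-1-(iodomethyl)-7-methyl-1,2,3,4,5,7a-hexahydro-3aH-indene-3a-carboxylate
Conditions: I2, PPh3, imidazole, CH2Cl2, 0 °C to rt
Reagents that add atoms: iodine, II
Why: Appel-type iodination (SN2 at the primary carbon) gives the Barbier handle and, done before the acid step, removes the hydroxyl group that would otherwise close a tetrahydrofuran onto the C7 cation.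

Step 12
Reactants: 21 methyl (1S,3aR,4R,7aR)-4-bromo-1-(iodomethyl)-7-methyl-1,2,3,4,5,7a-hexahydro-3aH-indene-3a-carboxylate
Product: 22 (1R,4S,5S,6S,9R)-9-bromo-4-(iodomethyl)-6-methyl-11-oxatricyclo[4.3.2.0^1,5]undecan-10-one
Conditions: TfOH (1.5 equiv), CH2Cl2, 0 °C
Reagents that add atoms: none
Why: Acid lactonisation of a γ,δ-unsaturated ester: Markovnikov protonation of the trisubstituted alkene gives the tertiary cation, the ester carbonyl on the same face captures it to close the γ-lactone (which fixes C6, since the ring can form only on the face that carries the carboxyl group), and triflate removes the methyl group from the dialkoxycarbenium ion.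

Step 13
Reactants: 23 6-methylhept-5-en-2-one
Product: 24 methyl 7-methyl-3-oxooct-6-enoate
Conditions: NaH, dimethyl carbonate, THF, reflux; aq. HCl work-up
Reagents that add atoms: dimethyl carbonate, COC(=O)OC
Why: Crossed Claisen C-acylation under equilibrating conditions takes place at the methyl group because that product forms the more stable β-keto ester enolate.

Step 14
Reactants: 24 methyl 7-methyl-3-oxooct-6-enoate
Product: 25 methyl 3-bromo-2,2-dimethyl-6-oxocyclohexane-1-carboxylate (racemic)
Conditions: 2,4,4,6-tetrabromocyclohexa-2,5-dien-1-one (1.1 equiv), MeNO2, 0 °C to rt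
Reagents that add atoms: 2,4,4,6-tetrabromocyclohexa-2,5-dien-1-one, O=C1C(Br)=CC(Br)(Br)C=C1Br
Why: Bromonium-induced cation–olefin cyclisation: Br+ adds to the trisubstituted alkene and the enol carbon of the β-keto ester closes the six-membered ring at the tertiary carbon, which places bromine next to the gem-dimethyl group, where substitution chemistry could not put it.

Step 15
Reactants: 25 methyl 3-bromo-2,2-dimethyl-6-oxocyclohexane-1-carboxylate
Product: 27 rac-4-bromo-3,3-dimethylcyclohexan-1-one, via keto acid 26 (not isolated)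
Conditions: 6 M HCl/AcOH, 90 °C
Reagents that add atoms: none
Why: Acidic ester hydrolysis and decarboxylation of the β-keto acid avoid the halide nucleophiles and bases that could attack the secondary bromide.

Step 16
Reactants: 27 rac-4-bromo-3,3-dimethylcyclohexan-1-one
Product: 28 (4R)-4-bromo-3,3-dimethylcyclohexan-1-one
Conditions: preparative chromatography on amylose tris(3,5-dimethylphenylcarbamate), CO2/i-PrOH
Reagents that add atoms: none
Why: Resolution on a chiral stationary phase separates the enantiomers without chemistry at the sensitive neopentylic C–Br centre, and the (4R) enantiomer is to be identified by anomalous X-ray scattering of the bromine atom.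

Step 17
Reactants: 22 (1R,4S,5S,6S,9R)-9-bromo-4-(iodomethyl)-6-methyl-11-oxatricyclo[4.3.2.0^1,5]undecan-10-one; 28 (4R)-4-bromo-3,3-dimethylcyclohexan-1-one
Product: 30 (1R,4R,5S,6S,9R)-9-bromo-4-{[(1R,4R)-4-bromo-1-hydroxy-3,3-dimethylcyclohexyl]methyl}-6-methyl-11-oxatricyclo[4.3.2.0^1,5]undecan-10-one, via alkylsamarium diiodide 29 (not isolated)
Conditions: SmI2 (2.5 equiv), NiI2 (2 mol%), 28 (1.5 equiv), THF, 0 °C; aq. NH4Cl
Reagents that add atoms: none
Why: Samarium Barbier reaction: SmI2 reduces the primary C–I bond well before the secondary C–Br bonds, and the alkylsamarium should add to the ketone from the equatorial side of the chair with equatorial bromine, because the axial C3 methyl blocks axial attack, giving the axial alcohol cis to bromine (1R); the epimer at the carbinol carbon that arises from the minor chair with axial bromine is to be removed by chromatography.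

Step 18
Reactants: 30 (1R,4R,5S,6S,9R)-9-bromo-4-{[(1R,4R)-4-bromo-1-hydroxy-3,3-dimethylcyclohexyl]methyl}-6-methyl-11-oxatricyclo[4.3.2.0^1,5]undecan-10-one
Product: 31 (1R,4R)-4-bromo-1-{[(1R,4R,5S,6S,9R)-9-bromo-6-methyl-10-oxo-11-oxatricyclo[4.3.2.0^1,5]undecan-4-yl]methyl}-3,3-dimethylcyclohexyl acetate
Conditions: Ac2O, DMAP (1 equiv), Et3N, CH2Cl2, 40 °C
Reagents that add atoms: acetic anhydride, CC(=O)OC(C)=O
Why: DMAP-catalysed (Steglich-type) acylation through the N-acetylpyridinium ion is strong enough for a hindered tertiary alcohol and leaves the lactone and both bromides alone.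

**Compound list**

1 | prop-2-yn-1-ol | C#CCO | starting material
2 | bromomagnesium prop-2-yn-1-olate | C#CCO[Mg]Br | intermediate
3 | [(1Z)-3-(bromomagnesiooxy)-2-methylprop-1-en-1-yl]magnesium bromide | Br[Mg]/C=C(/C)CO[Mg]Br | intermediate
4 | (2Z)-3-iodo-2-methylprop-2-en-1-ol | I/C=C(/C)CO | intermediate
5 | (2Z)-3-iodo-2-methylprop-2-enal | I/C=C(/C)C=O | intermediate
6 | (1Z)-1-iodo-2-methylbuta-1,3-diene | I/C=C(/C)C=C | intermediate
7 | 2,4-dibromobut-1-ene | C=C(Br)CCBr | starting material
8 | [(1Z)-2-methylbuta-1,3-dien-1-yl]lithium | [Li]/C=C(/C)C=C | intermediate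
9 | chloro[(1Z)-2-methylbuta-1,3-dien-1-yl]zinc | Cl[Zn]/C=C(/C)C=C | intermediate
10 | (3Z)-7-bromo-3-methyl-5-methylidenehepta-1,3-diene | C=C(CCBr)/C=C(C)\C=C | intermediate
11 | [(4Z)-5-methyl-3-methylidenehepta-4,6-dien-1-yl]magnesium bromide | C=C(CC[Mg]Br)/C=C(C)\C=C | intermediate
12 | chloromagnesium prop-2-yn-1-olate | C#CCO[Mg]Cl | intermediate
13 | {(1Z,6Z)-2-[(chloromagnesiooxy)methyl]-7-methyl-5-methylidenenona-1,6,8-trien-1-yl}magnesium bromide | C=C(CC/C(CO[Mg]Cl)=C/[Mg]Br)/C=C(C)\C=C | intermediate
14 | (2Z,6Z)-2-(bromomethylidene)-7-methyl-5-methylidenenona-6,8-dien-1-ol | C=C(CC/C(CO)=C/Br)/C=C(C)\C=C | intermediate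
15 | (2Z,6Z)-2-(bromomethylidene)-7-methyl-5-methylidenenona-6,8-dienal | C=C(CC/C(C=O)=C/Br)/C=C(C)\C=C | intermediate
16 | (2Z,6Z)-2-(bromomethylidene)-7-methyl-5-methylidenenona-6,8-dienoic acid | C=C(CC/C(C(=O)O)=C/Br)/C=C(C)\C=C | intermediate
17 | methyl (2Z,6Z)-2-(bromomethylidene)-7-methyl-5-methylidenenona-6,8-dienoate | C=C(CC/C(C(=O)OC)=C/Br)/C=C(C)\C=C | intermediate
18 | methyl (3aR,4R,7aR)-4-bromo-7-methyl-1-methylidene-1,2,3,4,5,7a-hexahydro-3aH-indene-3a-carboxylate | C=C1CC[C@@]2(C(=O)OC)[C@H](Br)CC=C(C)[C@@H]12 | intermediate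
19 | methyl (1S,3aR,4R,7aR)-1-[(9-borabicyclo[3.3.1]nonan-9-yl)methyl]-4-bromo-7-methyl-1,2,3,4,5,7a-hexahydro-3aH-indene-3a-carboxylate | C1CCC2CCCC1B2C[C@H]3CC[C@@]4(C(=O)OC)[C@H](Br)CC=C(C)[C@@H]34 | intermediate
20 | methyl (1S,3aR,4R,7aR)-4-bromo-1-(hydroxymethyl)-7-methyl-1,2,3,4,5,7a-hexahydro-3aH-indene-3a-carboxylate | OC[C@H]1CC[C@@]2(C(=O)OC)[C@H](Br)CC=C(C)[C@@H]12 | intermediate
21 | methyl (1S,3aR,4R,7aR)-4-bromo-1-(iodomethyl)-7-methyl-1,2,3,4,5,7a-hexahydro-3aH-indene-3a-carboxylate | IC[C@H]1CC[C@@]2(C(=O)OC)[C@H](Br)CC=C(C)[C@@H]12 | intermediate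
22 | (1R,4S,5S,6S,9R)-9-bromo-4-(iodomethyl)-6-methyl-11-oxatricyclo[4.3.2.0^1,5]undecan-10-one | IC[C@H]2CC[C@@]34C(=O)O[C@@](C)(CC[C@H]3Br)[C@@H]24 | intermediate
23 | 6-methylhept-5-en-2-one | CC(=O)CCC=C(C)C | starting material
24 | methyl 7-methyl-3-oxooct-6-enoate | COC(=O)CC(=O)CCC=C(C)C | intermediate
25 | methyl 3-bromo-2,2-dimethyl-6-oxocyclohexane-1-carboxylate (racemic) | COC(=O)C1C(=O)CCC(Br)C1(C)C | intermediate
26 | 3-bromo-2,2-dimethyl-6-oxocyclohexane-1-carboxylic acid (racemic) | OC(=O)C1C(=O)CCC(Br)C1(C)C | intermediate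
27 | rac-4-bromo-3,3-dimethylcyclohexan-1-one | O=C1CCC(Br)C(C)(C)C1 | intermediate
28 | (4R)-4-bromo-3,3-dimethylcyclohexan-1-one | O=C1CC[C@@H](Br)C(C)(C)C1 | intermediate
29 | {[(1R,4S,5S,6S,9R)-9-bromo-6-methyl-10-oxo-11-oxatricyclo[4.3.2.0^1,5]undecan-4-yl]methyl}samarium diiodide | I[Sm](I)C[C@H]2CC[C@@]34C(=O)O[C@@](C)(CC[C@H]3Br)[C@@H]24 | intermediate
30 | (1R,4R,5S,6S,9R)-9-bromo-4-{[(1R,4R)-4-bromo-1-hydroxy-3,3-dimethylcyclohexyl]methyl}-6-methyl-11-oxatricyclo[4.3.2.0^1,5]undecan-10-one | O[C@@]1(C[C@H]2CC[C@@]34C(=O)O[C@@](C)(CC[C@H]3Br)[C@@H]24)CC[C@@H](Br)C(C)(C)C1 | intermediate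
31 | (1R,4R)-4-bromo-1-{[(1R,4R,5S,6S,9R)-9-bromo-6-methyl-10-oxo-11-oxatricyclo[4.3.2.0^1,5]undecan-4-yl]methyl}-3,3-dimethylcyclohexyl acetate | CC(=O)O[C@@]1(C[C@H]2CC[C@@]34C(=O)O[C@@](C)(CC[C@H]3Br)[C@@H]24)CC[C@@H](Br)C(C)(C)C1 | target

**Step count and risks**

Total step count: 18. Longest linear sequence: 14 steps (steps 1–12, 17 and 18, from prop-2-yn-1-ol).

Steps most likely to fail:

Step 9. The s-cis form of the Z-diene is poorly populated, and the ester has no α-hydrogen to fix its position on the catalyst and is only weakly activated. The cycloaddition may therefore be slow, and the catalyst may not tell the two dienophile faces apart; warming to force it would start the 6π electrocyclisation of the cis-hexatriene. The fallback moves the cycloaddition to the aldehyde oxidation level; it sets out from enal 15 and returns at ester 18. Enal 15, a 2-alkyl-3-bromoacrolein, is a much stronger dienophile and binds the oxazaborolidinium ion in the established way of α-substituted acroleins (formyl C–H to the ring oxygen). With the (R)-configured catalyst at −78 to −40 °C it should give, by the same two bond formations, (3aR,4R,7aR)-4-bromo-7-methyl-1-methylidene-1,2,3,4,5,7a-hexahydro-3aH-indene-3a-carbaldehyde F1. Pinnick oxidation (NaClO2, NaH2PO4, 2-methylbut-2-ene) then gives (3aR,4R,7aR)-4-bromo-7-methyl-1-methylidene-1,2,3,4,5,7a-hexahydro-3aH-indene-3a-carboxylic acid F2, and methylation with MeI and K2CO3 gives 18.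

Step 5. The functionalised Grignard reagent 11 may be consumed by deprotonation of the acetylenic C–H of 12 or by decay of the alkylcopper intermediate before it adds, so that the carbomagnesiation stalls. The fallback builds the bromoacrylate from an ester enolate instead; it sets out from bromide 10 and returns at tetraene ester 17. Methyl 3,3-dimethoxypropanoate is deprotonated (LDA, THF/DMPU, −78 °C) and alkylated with 10 to give methyl (6Z)-2-(dimethoxymethyl)-7-methyl-5-methylidenenona-6,8-dienoate F3. Mild acetal hydrolysis (pyridinium p-toluenesulfonate, wet acetone) gives methyl (6Z)-2-formyl-7-methyl-5-methylidenenona-6,8-dienoate F4. Its chelated lithium enolate (LiHMDS, −78 °C) is O-sulfonylated with PhNTf2 to methyl (2Z,6Z)-7-methyl-5-methylidene-2-({[(trifluoromethyl)sulfonyl]oxy}methylidene)nona-6,8-dienoate F5, the chelate placing the triflate cis to the ester. Triflate–bromide exchange with LiBr and catalytic [Cp*Ru(MeCN)3]OTf, which keeps the alkene geometry, gives 17.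

Step 17. Electron transfer to the two secondary C–Br bonds or to the ketone may compete with reduction of the primary iodide, the alkylsamarium may enolise the ketone, and both chair forms of 28 (bromine equatorial or axial) may be attacked with little preference, which lowers the facial selectivity at the carbinol carbon. The fallback replaces the electron-transfer coupling by a polar organometallic addition at −78 °C; it sets out from iodide 22 and returns at alcohol 30. Iodine–lithium exchange (t-BuLi, 2 equiv, pentane/Et2O, −100 °C), which is faster than addition to the hindered bridged lactone, gives {[(1R,4S,5S,6S,9R)-9-bromo-6-methyl-10-oxo-11-oxatricyclo[4.3.2.0^1,5]undecan-4-yl]methyl}lithium F6. Transmetalation with anhydrous CeCl3 (THF, −78 °C) gives dichloro{[(1R,4S,5S,6S,9R)-9-bromo-6-methyl-10-oxo-11-oxatricyclo[4.3.2.0^1,5]undecan-4-yl]methyl}cerium F7. This weakly basic reagent adds to ketone 28 at −78 °C, where the chair with equatorial bromine is more strongly favoured, and aqueous work-up gives 30.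

**Further compounds**

F1 | step 9 | (3aR,4R,7aR)-4-bromo-7-methyl-1-methylidene-1,2,3,4,5,7a-hexahydro-3aH-indene-3a-carbaldehyde | C=C1CC[C@@]2(C=O)[C@H](Br)CC=C(C)[C@@H]12
F2 | step 9 | (3aR,4R,7aR)-4-bromo-7-methyl-1-methylidene-1,2,3,4,5,7a-hexahydro-3aH-indene-3a-carboxylic acid | C=C1CC[C@@]2(C(=O)O)[C@H](Br)CC=C(C)[C@@H]12
F3 | step 5 | methyl (6Z)-2-(dimethoxymethyl)-7-methyl-5-methylidenenona-6,8-dienoate | C=C(CCC(C(OC)OC)C(=O)OC)/C=C(C)\C=C
F4 | step 5 | methyl (6Z)-2-formyl-7-methyl-5-methylidenenona-6,8-dienoate | C=C(CCC(C=O)C(=O)OC)/C=C(C)\C=C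
F5 | step 5 | methyl (2Z,6Z)-7-methyl-5-methylidene-2-({[(trifluoromethyl)sulfonyl]oxy}methylidene)nona-6,8-dienoate | C=C(CC/C(C(=O)OC)=C/OS(=O)(=O)C(F)(F)F)/C=C(C)\C=C
F6 | step 17 | {[(1R,4S,5S,6S,9R)-9-bromo-6-methyl-10-oxo-11-oxatricyclo[4.3.2.0^1,5]undecan-4-yl]methyl}lithium | [Li]C[C@H]2CC[C@@]34C(=O)O[C@@](C)(CC[C@H]3Br)[C@@H]24
F7 | step 17 | dichloro{[(1R,4S,5S,6S,9R)-9-bromo-6-methyl-10-oxo-11-oxatricyclo[4.3.2.0^1,5]undecan-4-yl]methyl}cerium | Cl[Ce](Cl)C[C@H]2CC[C@@]34C(=O)O[C@@](C)(CC[C@H]3Br)[C@@H]24
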